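**Assumption:** the target is (14S)-14-methylhexadecyl 2,3-dihydroxybenzoate exactly as drawn, and thiophene, (S)-1-bromo-2-methylbutane, 1,8-dibromooctane and 2,3-dihydroxybenzoic acid are all bought.

## Retrosynthetic overview

1. C9–C12 of the side chain are traced back to the four ring carbons of thiophene (1), used as a traceless butane-1,4-diyl linchpin. The last step is a dearomatising Raney-nickel hydrodesulfurization of a 2,5-dialkylthiophene.
2. C12–C13 disconnection: 2-thienyllithium + (S)-1-bromo-2-methylbutane (2, chiral pool; supplies C13–C16 and the C14 stereocentre) gives 3.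
3. C8–C9 disconnection: 5-lithio-3 + symmetric 1,8-dibromooctane (4), mono-alkylation, gives bromide 5.
4. Ester disconnection at the alkyl C–O bond: the carboxylate of unprotected 2,3-dihydroxybenzoic acid (6) + 5 gives thienyl ester 7, which is desulfurized to Gentiside C (8).
5. Rings: none is formed. The catechol ring is bought intact; the thiophene ring is bought and destroyed in the final step.

## Route

**Step 1**
Reactants: 1, thiophene; 2, (S)-1-bromo-2-methylbutane
Product: 3, 2-[(2S)-2-methylbutyl]thiophene
Conditions: 1 (1.5 equiv), n-BuLi (1.3 equiv), THF, −78 → 0 °C, 1 h; then 2 (1.0 equiv), 0 → 55 °C, 16 h; distil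
Reagents that add atoms: (S)-1-bromo-2-methylbutane, CC[C@H](C)CBr (n-BuLi leaves no atoms)
Why: α-lithiation of thiophene followed by SN2 alkylation with a β-branched primary bromide (the same reaction type as the routine 2-ethylhexylation of thiophene); the stereocentre is β to the reacting carbon and has no acidic hydrogen, so the (S) configuration of the chiral-pool bromide is carried over unchanged.

**Step 2**
Reactants: 3, 2-[(2S)-2-methylbutyl]thiophene; 4, 1,8-dibromooctane
Product: 5, 2-(8-bromooctyl)-5-[(2S)-2-methylbutyl]thiophene
Conditions: n-BuLi (1.05 equiv), THF, −78 → 0 °C, 1 h; cannulate into 4 (4 equiv), THF, −78 °C → rt, 12 h; excess 4 recovered by distillation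
Reagents that add atoms: 1,8-dibromooctane, BrCCCCCCCCBr
Why: the only free α-position (C5) is lithiated selectively, and inverse addition into excess symmetric dibromide gives statistical mono-SN2 alkylation; the remote stereocentre is not involved.

**Step 3**
Reactants: 5, 2-(8-bromooctyl)-5-[(2S)-2-methylbutyl]thiophene; 6, 2,3-dihydroxybenzoic acid
Product: 7, 8-{5-[(2S)-2-methylbutyl]thiophen-2-yl}octyl 2,3-dihydroxybenzoate
Conditions: 6 (1.5 equiv), KHCO3 (1.5 equiv), KI (0.1 equiv), DMF, 60 °C, 12 h, N2
Reagents that add atoms: 2,3-dihydroxybenzoic acid, OC(=O)c1cccc(O)c1O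
Why: chemoselective carboxylate O-alkylation (SN2); bicarbonate deprotonates only the CO2H (pKa about 3) and not the phenols (pKa 10 or higher), so the catechol needs no protection and the thiophene is inert.

**Step 4 (key step)**
Reactants: 7, 8-{5-[(2S)-2-methylbutyl]thiophen-2-yl}octyl 2,3-dihydroxybenzoate
Product: 8, Gentiside C, (14S)-14-methylhexadecyl 2,3-dihydroxybenzoate
Conditions: Raney Ni (W-2, washed neutral, solvent-exchanged, about 10 wt equiv), H2 (1 atm), THF, 50 °C; filter through Celite, wash cake with EtOAc/1% AcOH
Reagents that add atoms: none (H2 only; sulfur leaves as nickel sulfide)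
Why: Raney-nickel reductive desulfurization of a thiophene cleaves both C–S bonds and saturates the four ring carbons to give the unbranched C9–C12 segment; the aryl ester and phenols are not reduced at 1 atm and 50 °C in a non-nucleophilic solvent, and C14 carries no C–S bond, so its configuration is retained.

## Compound list

1 | thiophene | c1ccsc1 | starting material
2 | (S)-1-bromo-2-methylbutane | CC[C@H](C)CBr | starting material
3 | 2-[(2S)-2-methylbutyl]thiophene | CC[C@H](C)Cc1cccs1 | intermediate
4 | 1,8-dibromooctane | BrCCCCCCCCBr | starting material
5 | 2-(8-bromooctyl)-5-[(2S)-2-methylbutyl]thiophene | CC[C@H](C)Cc1ccc(CCCCCCCCBr)s1 | intermediate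
6 | 2,3-dihydroxybenzoic acid | OC(=O)c1cccc(O)c1O | starting material
7 | 8-{5-[(2S)-2-methylbutyl]thiophen-2-yl}octyl 2,3-dihydroxybenzoate | CC[C@H](C)Cc1ccc(CCCCCCCCOC(=O)c2cccc(O)c2O)s1 | intermediate
8 | Gentiside C, (14S)-14-methylhexadecyl 2,3-dihydroxybenzoate | CC[C@H](C)CCCCCCCCCCCCCOC(=O)c1cccc(O)c1O | target

## Summary

Total step count: 4, with no protecting groups.
Longest linear sequence: 4 (1 or 2 → 3 → 5 → 7 → 8).

Steps most likely to fail:

1. **Step 4 (Raney Ni on the free catechol ester).** Risks are nickel chelation or adsorption of the catechol, residual olefins from incomplete saturation, and partial erosion at C14 if Ni–H double-bond migration runs from C11/C12 toward C13/C14 before saturation. The ee should be checked on the alcohol released from 8. Fallback: reverse the order of events. Alkylate lithiated 3 with THP-protected 8-bromooctan-1-ol, desulfurize the simple thienyl alcohol (no ester or catechol present) to (S)-14-methylhexadecan-1-ol, then attach 6 last by Mitsunobu esterification. If migration is the problem, pre-reduce the thiophene to the tetrahydrothiophene by ionic hydrogenation (Et3SiH/TFA) so that C–S hydrogenolysis proceeds without diene intermediates.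

2. **Step 1 (SN2 on a β-branched bromide; slow, with E2 competition).** Fallback: reverse the polarity. Make the Grignard reagent from 2 (stereocentre β to Mg, configurationally safe) and couple it with 2-bromothiophene by Ni(dppp)Cl2-catalysed Kumada–Corriu coupling.

3. **Step 2 (statistical mono-alkylation of the dibromide; bis-thienyl octane and elimination by-products).** Fallback: form the C8–C9 bond by electrophilic substitution instead. Friedel–Crafts acylation of 3 at C5 with 8-bromooctanoyl chloride (SnCl4, CH2Cl2), then ionic deoxygenation of the thienyl ketone (Et3SiH/TFA) to give 5, at the cost of one extra step.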